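(The earlier runs and the new flask come from a simulation on assumed constants, noise included.)

Pseudo-first-order reckoning is impossible for the alpha flask: its 90.0 mM of partner is 1.50 times its 60.0 mM of starting material, the limiting reagent, so both fall together.

| flask | starting material | partner | time |
|---|---|---|---|
| gamma | 150 mM | 225 mM |  |
| epsilon | 60.0 mM | 135 mM |  |
| eta | 300 mM | 225 mM |  |
| zeta | 150 mM | 680 mM |  |
| alpha | 60.0 mM | 90.0 mM | 5.1 h |

| run | time / h | [target] / mM |
|---|---|---|
| gamma run | 0.20 | 7.4 |
| gamma run | 0.32 | 11.8 |
| gamma run | 0.51 | 19.2 |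
| gamma run | 0.81 | 26.2 |
| gamma run | 1.3 | 37.5 |
| gamma run | 2.0 | 50.5 |
| gamma run | 3.2 | 61.6 |
| gamma run | 5.1 | 70.5 |
| epsilon run | 0.20 | 1.8 |
| epsilon run | 0.32 | 2.8 |
| epsilon run | 0.51 | 4.8 |
| epsilon run | 0.81 | 7.2 |
| epsilon run | 1.3 | 11.0 |
| epsilon run | 2.0 | 15.5 |
| epsilon run | 3.2 | 20.3 |
| epsilon run | 5.1 | 26.5 |
| eta run | 0.20 | 15.6 |
| eta run | 0.32 | 23.1 |
| eta run | 0.51 | 34.1 |
| eta run | 0.81 | 49.3 |
| eta run | 1.3 | 66.6 |
| eta run | 2.0 | 82.4 |
| eta run | 3.2 | 97.1 |
| eta run | 5.1 | 104.4 |
| zeta run | 0.20 | 22.6 |
| zeta run | 0.32 | 33.1 |
| zeta run | 0.51 | 48.5 |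
| zeta run | 0.81 | 64.7 |
| zeta run | 1.3 | 81.5 |
| zeta run | 2.0 | 92.8 |
| zeta run | 3.2 | 93.4 |
| zeta run | 5.1 | 84.4 |

(standard deviation of a reading: 0.4 mM)

* the power of [starting material] that the first rate follows, about the charge of the gamma run; measure it at two percent of starting material made into target (one fixed amount of target, the same in the runs compared)
* the power of [partner] that the first rate follows, about the charge of the gamma run; measure it at two percent of starting material made into target
* target in the alpha run at 5.1 h, as a share of the starting material charged

- Overall: starting material + partner -> target.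
- Constant volume, constant temperature.
- "The second partner" is partner.
- An order is taken over about fifteen percent of the charge, up and down.

*What are the orders?* From the target at 0.20 h, eta against gamma gives 1.08 in starting material and zeta against gamma gives 1.01 in partner. These spans are wider than the one asked, but I commit to first order in each.

*Then what rate do you integrate?* Rate = k(S − x)(P − x), with S and P the charges and x the target. In closed form, ln[(P − x)S / ((S − x)P)] = (P − S)kt.

*Which k?* I use the pair constant, the apparent second-order constant that makes this closed form pass through one chosen reading, with any loss folded in. The epsilon flask has the alpha charge of starting material, and at 3.2 h its target stands at 33.8% of that charge. That reading gives 1.04 M⁻¹ h⁻¹.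

*And alpha?* The exponential is 1.17, so target is 20.5 mM, or 34.1%. That is about the epsilon amount used.

*But is k constant?* No. The zeta flask falls from 93.4 mM to 84.4 mM, so target is being lost there. The epsilon reading at 5.1 h gives a lower constant, 0.952 M⁻¹ h⁻¹. Carried to alpha, it gives 1.16 and 32.0%. I hold to 34.1%, with that as my low side.

The forecast gives 1.03, 1 and 33%, a little below my share, and says: “Subtracting about 2 mM of loss leaves about 20 mM, or 33%”.

The flask gives orders of 1.0 and 1.0, and 33.7% in the alpha flask, which is 0.40 percentage points under my share.

    starting material + partner ⇌ target + by-product (1.246 M⁻¹ h⁻¹, 0.8676 M⁻¹ h⁻¹)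
    target + partner → side product (0.1764 M⁻¹ h⁻¹)
    2 starting material → homo dimer (0.3190 M⁻¹ h⁻¹)

The reaction to homo dimer moves the readings by 13 in units of the scatter, root mean square. Carried to the gamma flask, the pair constant puts target at a quarter of the starting material at 1.35 h, and the gamma flask gets there at 1.26 h, earlier by 0.0900 h.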